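The smaller charge in maple, alder and larch is the nucleophile, 0.0160 M against 0.020 M of electrophile, which makes it the limiting reagent.

| flask | electrophile | nucleophile | remark | time |
|---|---|---|---|---|
| Thursday's | 0.020 M | 0.016 M | run made earlier |  |
| Friday's | 0.010 M | 0.016 M | run made earlier |  |
| Monday's | 0.015 M | 0.016 M | run made earlier |  |
| Saturday's | 0.020 M | 0.024 M | run made earlier |  |
| maple | 0.020 M (fed, over 8.0 h) | 0.0160 M | all else is in the flask from the start; the feed brings no volume worth counting | 10 h |
| alder | 0.020 M | 0.0160 M (fed, over 8.0 h) | all else is in the flask from the start; the feed brings no volume worth counting | 10 h |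
| larch | 0.020 M | 0.0160 M | everything together at the start | 10 h |

| run | time / h | target / % | electrophile / % |
|---|---|---|---|
| Thursday's | 1.00 | 9 | 90 |
| Thursday's | 2.00 | 12 | 88 |
| Thursday's | 3.00 | 19 | 86 |
| Thursday's | 4.00 | 18 | 80 |
| Thursday's | 5.00 | 21 | 80 |
| Thursday's | 6.00 | 22 | 76 |
| Friday's | 1.00 | 15 | 91 |
| Friday's | 1.50 | 13 | 83 |
| Friday's | 2.50 | 19 | 85 |
| Friday's | 4.00 | 25 | 79 |
| Friday's | 8.00 | 31 | 68 |
| Friday's | 12.0 | 41 | 60 |
| Monday's | 0.833 | 10 | 93 |
| Monday's | 2.50 | 16 | 84 |
| Monday's | 4.00 | 20 | 80 |
| Monday's | 6.00 | 25 | 74 |
| Monday's | 10.0 | 32 | 67 |
| Monday's | 12.0 | 39 | 65 |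
| Saturday's | 1.00 | 14 | 86 |
| Saturday's | 2.00 | 18 | 79 |
| Saturday's | 3.00 | 26 | 78 |
| Saturday's | 6.00 | 33 | 68 |
| Saturday's | 12.0 | 44 | 56 |

(standard deviation of a reading: 1.5 percentage points)

- what was read earlier has a scatter of 1.5 percentage points, one standard deviation

* which flask leads in amount of target, in percent of the electrophile charged ("all alike" within 1.5 percentage points) (maple / alder / larch / all alike)
* how much target is there at the end, in percent of the electrophile charged: maple
* how much target is there at the end, in percent of the electrophile charged: alder
* how much target is there at the end, in percent of the electrophile charged: larch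

Two chemists dispute this. The first writes the balance of the nucleophile: one is spent per target, so target can climb to 80.0% of the electrophile charged. In Thursday's last reading target and electrophile add to 98.0%, so he counts no side loss. With equal charges, he expects the flasks level within 1.5 percentage points.

The second chemist, who made the forecast, reads the hours. From 1.00 h to 6.00 h, Thursday's readings of target grew 2.44 times, close to the root of the time ratio, 2.45, although by the first chemist's balance just 27.5% of the nucleophile is spent. His words are “Feeding gives no relief from inhibition”, and his forecast puts larch first with 26%, then maple with 20% and alder with 18%.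

My own reckoning takes the root of time and scales Thursday's last reading back, which gives 8.98%. This one-hour figure is the target a recipe would show after 1.00 h on its root-of-time line. Larch is Thursday's recipe, so scaling forward to 10 h gives 28.4%, from a reading with a scatter of 1.5 points. That is more than the forecast's 26%.

The flasks give 20.3% for maple, 22.4% for alder and 28.4% for larch, so larch leads.

    nucleophile + acid set free ⇌ protonated nucleophile, settled at all times (K = 10900 L mol⁻¹)
    nucleophile ⇌ dormant form (K = 1.25, k = 0.486 h⁻¹)
    electrophile + nucleophile → acid set free + target (k = 8.39 L mol⁻¹ h⁻¹)
    nucleophile + acid set free ⇌ idle adduct, settled at all times (K = 12400 L mol⁻¹)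

The one-hour figure's 28.4% lies on larch, and Friday's recipe, with 11.8% from its last reading, gives 37.4% at 10 h against the 37.3% it holds when stopped then. The first chemist's level flasks stand at 100 h: larch has 45.6%, maple 45.3% and alder 45.4%, within 1.5 points, though below his 80.0%. In maple, the exchange of nucleophile with dormant form has a half-life of 0.792 h, both ways together, while the target-forming step would by itself halve the nucleophile in 5.2 h at 10.0 h, which is slower. At 10.0 h, maple holds c(dormant form) = 0.00498 M, with nucleophile at 18.6% of its own charge.

Readings and results were generated by integration for an exercise; noise was put on by code.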